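**Retrosynthetic overview**
1. The target comes from its 3'-O-TBS ether. The last step only frees the ring B phenol.
2. Rings C and A are cut together into three pieces. These are the ring B aldehyde (C2), the bis(silyl enol ether) of acetylacetone (C3–C4–C4a–C8a–C8) and prenylmalonyl dichloride (C5–C6–C7, carrying the 6-prenyl group).
3. Ring order going forward: ring B is bought. Ring C forms first, by a catalytic asymmetric vinylogous aldol that sets C2, followed by O1–C8a closure. Ring A forms second in the same flask, by [3+3] double C-acylation at C4a and C8.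
4. O1 sits on C8a before ring A exists and the malonyl unit is symmetric, so only the 6-prenyl isomer can form. The C2–O1 bond is never broken after it is set.
5. The ring B aldehyde comes from 2-bromoisovanillin (silylation, Stille prenylation). The dichloride comes from diethyl malonate and prenyl bromide.

Assumption: the (S)-BINOL/Ti(OiPr)4 catalyst is taken to attack the Si face of the aryl aldehyde, as it does with benzaldehyde-type substrates (S ligand gives S carbinol). The first batch is checked by chiral HPLC and CD, and (R)-BINOL is used if the sense is reversed.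

**Step 1**
Reactants: 1 2-bromo-3-hydroxy-4-methoxybenzaldehyde
Product: 2 2-bromo-3-(tert-butyldimethylsilyloxy)-4-methoxybenzaldehyde
Conditions: TBSCl (1.2 equiv), imidazole (2 equiv), DMF, rt, 6 h
Reagents that add atoms: tert-butyldimethylsilyl chloride, CC(C)(C)[Si](C)(C)Cl
Why: Imidazole-promoted O-silylation masks the only acidic OH, which would otherwise bind the titanium catalyst and be acylated by the dichloride in step 6, and the hindered aryl TBS ether survives palladium, silyl triflate and acid chloride conditions.

**Step 2**
Reactants: 2 2-bromo-3-(tert-butyldimethylsilyloxy)-4-methoxybenzaldehyde; 3 tributyl(3-methylbut-2-enyl)stannane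
Product: 4 3-(tert-butyldimethylsilyloxy)-4-methoxy-2-(3-methylbut-2-enyl)benzaldehyde
Conditions: Pd(PPh3)4 (5 mol %), toluene, 110 °C, 16 h
Reagents that add atoms: none
Why: In this Stille cross-coupling the ortho formyl group speeds oxidative addition into the hindered C–Br bond and reductive elimination occurs at the unsubstituted allyl terminus, so the linear prenyl arene forms under neutral conditions that spare the aldehyde and the silyl ether.

**Step 3**
Reactants: 5 acetylacetone
Product: 6 2,4-bis(trimethylsilyloxy)penta-1,3-diene
Conditions: TMSOTf (2.2 equiv), Et3N (2.5 equiv), Et2O, 0 °C to rt; distilled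
Reagents that add atoms: trimethylsilyl trifluoromethanesulfonate, C[Si](C)(C)OS(=O)(=O)C(F)(F)F
Why: Double soft enolisation and silylation of a 1,3-diketone with a silyl triflate and a tertiary amine gives the known Chan-type diene, a neutral equivalent of the acetylacetone dianion.

**Step 4**
Reactants: 7 diethyl malonate; 8 1-bromo-3-methylbut-2-ene (prenyl bromide)
Product: 10 2-(3-methylbut-2-enyl)malonic acid, via diethyl prenylmalonate 9 (not isolated)
Conditions: 7 (1.3 equiv), NaOEt, EtOH, 0 °C to rt; then KOH, H2O, 40 °C; then cold 2 M HCl to pH 1; recrystallised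
Reagents that add atoms: potassium hydroxide, [K+].[OH-]
Why: Malonic ester alkylation (SN2 at the primary allylic carbon) is followed by saponification in the same flask, and cold acidification avoids decarboxylation and acid-induced lactonisation onto the alkene.

**Step 5**
Reactants: 10 2-(3-methylbut-2-enyl)malonic acid
Product: 11 2-(3-methylbut-2-enyl)malonyl dichloride
Conditions: (COCl)2 (2.4 equiv), DMF (cat.), CH2Cl2, 0 °C to rt, N2 sweep; evaporated below 30 °C, used crude
Reagents that add atoms: oxalyl chloride, O=C(Cl)C(=O)Cl
Why: DMF-catalysed (Vilsmeier-type) acid chloride formation runs at or below room temperature, where trisubstituted alkenes of this kind are tolerated as long as the HCl is swept out of the solution.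

**Step 6**
Reactants: 4 3-(tert-butyldimethylsilyloxy)-4-methoxy-2-(3-methylbut-2-enyl)benzaldehyde; 6 2,4-bis(trimethylsilyloxy)penta-1,3-diene; 11 2-(3-methylbut-2-enyl)malonyl dichloride
Product: 14 (2S)-2-[3-(tert-butyldimethylsilyloxy)-4-methoxy-2-prenylphenyl]-5,7-dihydroxy-6-prenylchroman-4-one, via bis-TMS aldol adduct 12 (not isolated), via (S)-6-methyldihydropyranone 13 (not isolated)
Conditions: 4, 6 (1.2 equiv), (S)-BINOL (10 mol %), Ti(OiPr)4 (10 mol %), 4 Å MS, toluene, 0 °C, 24 h; then TMSOTf (20 mol %), −20 to 0 °C, 1 h; then 2,6-di-tert-butyl-4-methylpyridine (2.5 equiv), 11 (1.5 equiv, slow addition), 0 to 60 °C, 12 h; pH 7 buffer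
Reagents that add atoms: none
Why: Proposed new method: the first two events are known chemistry (a BINOL–titanium vinylogous Mukaiyama aldol of a Chan-type diene, here on the Si face of 4 to set C2 as S, then silyl-triflate ring closure of 12 with loss of hexamethyldisiloxane, which never breaks the C2–O bond), and the new part is that 13, whose C8a oxygen is already an ether and whose C4 ketone cannot enolise towards C4a, cannot close to a 2-pyrone and can only meet the 1,3-bis-electrophile 11 as a C4a/C8 bis-nucleophile, so that C-acylation, loss of HCl to an acylketene, enolisation to a dienylketene, 6π closure and tautomerisation give the phloroglucinol ring with the prenyl carbon locked between the two new phenols whichever acylation comes first, the closest known reaction types being the Effenberger annulation of enol ethers with malonyl dichloride (phloroglucinol monoethers, bicyclic triones) and the [3+3] cyclisations of 1,3-bis(silyloxy)dienes.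

**Step 7**
Reactants: 14 (2S)-2-[3-(tert-butyldimethylsilyloxy)-4-methoxy-2-prenylphenyl]-5,7-dihydroxy-6-prenylchroman-4-one
Product: 15 (2S)-5,7-dihydroxy-2-[3-hydroxy-4-methoxy-2-(3-methylbut-2-enyl)phenyl]-6-(3-methylbut-2-enyl)chroman-4-one (target)
Conditions: TBAF (1.1 equiv), AcOH (1.3 equiv), THF, 0 °C, 30 min
Reagents that add atoms: none
Why: Fluoride cleaves the aryl silyl ether, and the acetic acid buffer keeps the ring A phenols protonated, so there is no retro-oxa-Michael racemisation at C2 and the prenyl groups are untouched.

**Compound list**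
1 | 2-bromo-3-hydroxy-4-methoxybenzaldehyde (2-bromoisovanillin) | COc1ccc(C=O)c(Br)c1O | starting material
2 | 2-bromo-3-(tert-butyldimethylsilyloxy)-4-methoxybenzaldehyde | COc1ccc(C=O)c(Br)c1O[Si](C)(C)C(C)(C)C | intermediate
3 | tributyl(3-methylbut-2-enyl)stannane | CCCC[Sn](CCCC)(CCCC)CC=C(C)C | starting material
4 | 3-(tert-butyldimethylsilyloxy)-4-methoxy-2-(3-methylbut-2-enyl)benzaldehyde | COc1ccc(C=O)c(CC=C(C)C)c1O[Si](C)(C)C(C)(C)C | intermediate
5 | acetylacetone | CC(=O)CC(C)=O | starting material
6 | 2,4-bis(trimethylsilyloxy)penta-1,3-diene (E/Z mixture; the geometry is lost in step 6) | C=C(O[Si](C)(C)C)C=C(C)O[Si](C)(C)C | intermediate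
7 | diethyl malonate | CCOC(=O)CC(=O)OCC | starting material
8 | 1-bromo-3-methylbut-2-ene | CC(C)=CCBr | starting material
9 | diethyl 2-(3-methylbut-2-enyl)malonate | CCOC(=O)C(CC=C(C)C)C(=O)OCC | intermediate
10 | 2-(3-methylbut-2-enyl)malonic acid | OC(=O)C(CC=C(C)C)C(=O)O | intermediate
11 | 2-(3-methylbut-2-enyl)malonyl dichloride | ClC(=O)C(CC=C(C)C)C(Cl)=O | intermediate
12 | (6S)-6-[3-(tert-butyldimethylsilyloxy)-4-methoxy-2-prenylphenyl]-2,6-bis(trimethylsilyloxy)hex-2-en-4-one | COc1ccc([C@@H](O[Si](C)(C)C)CC(=O)C=C(C)O[Si](C)(C)C)c(CC=C(C)C)c1O[Si](C)(C)C(C)(C)C | intermediate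
13 | (2S)-2-[3-(tert-butyldimethylsilyloxy)-4-methoxy-2-prenylphenyl]-6-methyl-2,3-dihydro-4H-pyran-4-one | COc1ccc([C@@H]2CC(=O)C=C(C)O2)c(CC=C(C)C)c1O[Si](C)(C)C(C)(C)C | intermediate
14 | (2S)-2-[3-(tert-butyldimethylsilyloxy)-4-methoxy-2-prenylphenyl]-5,7-dihydroxy-6-prenylchroman-4-one | COc1ccc([C@@H]2CC(=O)c3c(cc(O)c(CC=C(C)C)c3O)O2)c(CC=C(C)C)c1O[Si](C)(C)C(C)(C)C | intermediate
15 | (2S)-5,7-dihydroxy-2-[3-hydroxy-4-methoxy-2-(3-methylbut-2-enyl)phenyl]-6-(3-methylbut-2-enyl)chroman-4-one | COc1ccc([C@@H]2CC(=O)c3c(cc(O)c(CC=C(C)C)c3O)O2)c(CC=C(C)C)c1O | target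

**Step count and risks**
Total steps: 7. Longest linear sequence: 4 (1 → 2 → 4 → 14 → 15). The malonate branch 7 → 10 → 11 → 14 → 15 is equally long.

**Step 6 is the most likely to fail.**
- The first, intermolecular C-acylation must occur on a deactivated push–pull enol ether.
- 13 can be lost by retro-oxa-Michael opening to the achiral cinnamoylacetone. This costs yield rather than ee.
- The phenols of 14 can be acylated by surplus 11.
- A modest ee can be raised by recrystallising 14 or 15.

The fallback sets out from 4 and comes back at 14. It replaces the [3+3] union by a [4+2] union in which C8 arrives as a regiodefined carbanion and ring A closes through a thermal acylketene.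
- Aldehyde 4 and Brassard's diene (1,3-dimethoxy-1-trimethylsilyloxybuta-1,3-diene) react under (S)-BINOL/Ti(OiPr)4 catalysis. This gives (6S)-6-[3-(tert-butyldimethylsilyloxy)-4-methoxy-2-prenylphenyl]-4-methoxy-5,6-dihydro-2H-pyran-2-one F1.
- tert-Butyl acetoacetate is alkylated with 8 (NaH, THF) to give tert-butyl 2-acetyl-5-methylhex-4-enoate F2.
- The dianion of F2 (NaH, then n-BuLi, −78 °C, 2.2 equiv) adds to the lactone carbonyl of F1 and opens it. This gives tert-butyl (6E,9S)-9-aryl-9-hydroxy-7-methoxy-2-prenyl-3,5-dioxonon-6-enoate F3.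
- Heating F3 with pyridinium p-toluenesulfonate (10 mol %) in toluene at 110 °C closes the hydroxyl onto the future C8a ketone with loss of methanol (ring C).
- In the same flask the β-keto ester expels tert-butanol, and the resulting acylketene closes onto C4a by 6π electrocyclisation (ring A). This gives 14.

**Step 2 is second.** The prenyl group may be delivered through its γ carbon (reverse prenyl), or the doubly ortho-substituted bromide may couple slowly. The fallback sets out from 2 and comes back at 4.
- Stille coupling with allyltributylstannane, which has no α/γ ambiguity, gives 2-allyl-3-(tert-butyldimethylsilyloxy)-4-methoxybenzaldehyde F4.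
- The trisubstituted alkene is then built by cross-metathesis of F4 with excess 2-methylbut-2-ene (second-generation Grubbs catalyst, CH2Cl2, 40 °C). This gives 4.

**Step 5 is third.** HCl released during chloride formation can add to the prenyl alkene, and the crude dichloride cannot be purified by hot distillation without forming the chlorocarbonyl ketene. The fallback sets out from 10 and comes back at 11.
- 10 is persilylated with hexamethyldisilazane (neat, 60 °C) to give bis(trimethylsilyl) 2-(3-methylbut-2-enyl)malonate F5.
- F5 is treated with oxalyl chloride and catalytic DMF in CH2Cl2 at 0 °C. The chloride then forms under neutral conditions, with a chlorosilane leaving in place of HCl.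

**Further compounds**
F1 | step 6 | (6S)-6-[3-(tert-butyldimethylsilyloxy)-4-methoxy-2-prenylphenyl]-4-methoxy-5,6-dihydro-2H-pyran-2-one | COc1ccc([C@@H]2CC(OC)=CC(=O)O2)c(CC=C(C)C)c1O[Si](C)(C)C(C)(C)C
F2 | step 6 | tert-butyl 2-acetyl-5-methylhex-4-enoate (racemic) | CC(=O)C(CC=C(C)C)C(=O)OC(C)(C)C
F3 | step 6 | tert-butyl (6E,9S)-9-[3-(tert-butyldimethylsilyloxy)-4-methoxy-2-prenylphenyl]-9-hydroxy-7-methoxy-2-(3-methylbut-2-enyl)-3,5-dioxonon-6-enoate (epimers at C2) | COc1ccc([C@@H](O)C/C(OC)=C\C(=O)CC(=O)C(CC=C(C)C)C(=O)OC(C)(C)C)c(CC=C(C)C)c1O[Si](C)(C)C(C)(C)C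
F4 | step 2 | 2-allyl-3-(tert-butyldimethylsilyloxy)-4-methoxybenzaldehyde | C=CCc1c(C=O)ccc(OC)c1O[Si](C)(C)C(C)(C)C
F5 | step 5 | bis(trimethylsilyl) 2-(3-methylbut-2-enyl)malonate | C[Si](C)(C)OC(=O)C(CC=C(C)C)C(=O)O[Si](C)(C)C
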